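# Proposed total synthesis of 4'''-hydroxytrianguletin by Claisen closure of ring D

## The problem

4'''-Hydroxytrianguletin (19) joins two polyphenolic halves through one methylene carbon: C8 of the flavonol kaempferide (rings A, B and C) and D1 of a fully substituted benzene, ring D, whose D3 carries a 3-(4-hydroxyphenyl)propanoyl chain ending in ring E. The molecule has no stereocentre, so the whole difficulty is regiochemical. Ring D bears six different substituents in a fixed order (D1 CH2, D2 OH, D3 acyl, D4 OH, D5 CH3, D6 OCH3), the bridge must sit at C8 and not at C6 of ring A, and only one of the three ring D oxygens is methylated. Six free phenols make the target sensitive to air in base, the methylene bridge between two phloroglucinol-type rings can scramble through quinone methides in alkali or strong acid, and the chromone ring C is opened by hard nucleophiles; the last steps therefore have to be neutral. Building ring D by successive electrophilic substitutions on a phloroglucinol would mean placing C-methyl, C-acyl and C-arylmethyl groups on positions of almost equal reactivity. The feature that offers another way is that ring D has oxygen on alternate carbons (D2, D4, D6) with the acyl group on D3 between two of them. This is the pattern of a tetraketide closed between D3 and D4, and the two carbon substituents (D5 CH3, D1 CH2) lie on what would be the internal, enolizable carbons C2 and C4 of an open 3,5,7-triketo ester. Both groups can therefore be introduced by enolate chemistry before ring D exists.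

## Retrosynthesis

**Target 19 to 17.** The four benzyl–oxygen bonds of 18 (3-O, 5-O and 7-O of the flavonol, and the ring E oxygen) are cut first, then the O–CH3 bond at D6, which leads to the ring D triol 17. Benzyl ethers are chosen because one neutral hydrogenolysis frees all phenols without touching the bridge. The D6 methyl is added after ring D is aromatic because only then do the three oxygens differ clearly: D6-OH is para to the ketone and the most acidic, while D2-OH and D4-OH flank the carbonyl. Placing the methyl earlier, as an enol ether in the open chain, would weaken the ester that has to be attacked in the ring closure. The forward steps ask for selective mono-methylation and for hydrogenolysis that spares the C2=C3 bond and the aryl ketone.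

**17 to 15 (key disconnection).** Ring D is opened at the D3–D4 bond to give triketo ester 15. In 15, C1 is the ester (future D4), C2 carries the methyl (D5), C3, C5 and C7 are ketones, C4 carries the flavonylmethyl group (D1) and C6 is the future D3. The neighbouring cuts (CH2–D1, CH2–C8 or D3–acyl) all lead back to electrophilic substitution on a separately prepared, highly substituted phloroglucinol. The D3–D4 cut instead turns a hexasubstituted arene into a chain in which every substituent sits on an activated carbon. Precursor 15 has one ring less and needs no regiocontrol on an aromatic nucleus. The forward reaction has to make the C6 enolate attack the C1 ester (Claisen mode) in preference to aldol, lactonization and chain-cleavage pathways; the cyclohexanetrione 16 then aromatizes to 17.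

**15 to 8 and 13.** The C7 carbonyl of 15 is masked as the dioxolane in 14, and 14 is cut at the C4–CH2 bond into diketo ester 8 and benzylic bromide 13. With C7 masked, C4 is the only carbon of 8 lying between two ketones, so a carbonate base is enough and the alkylation is regioselective. The other order (alkylating the dianion of 6 with 13, then acylating at the now secondary C4) would expose the chromone to lithium amide or alkyllithium bases and would require acylation at a hindered carbon. The cut is convergent: it separates the flavonol from the polyketide chain. The forward reaction asks for C- over O-alkylation and for mono-alkylation.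

**8 to 6 and 5, and 5 to 1.** Bond C4–C5 of 8 is cut to give dianion 7 of methyl 2-methylacetoacetate (6) and Weinreb amide 5. The C-methyl group of ring D is thus bought with 6. Amide 5 goes back through ester 4 and β-keto ester 3 to the benzyl-protected acid 1 by a two-carbon homologation and ketalization. The forward reaction is a crossed Claisen acylation at the terminal carbon of a dianion; an amide is preferred over an ester because its tetrahedral adduct does not release the acidic product until work-up.

**13 to 9.** The C–Br bond of 13 goes back to alcohol 12, the C8–CH2OH bond to iodide 11, the C8–I bond to tribenzyl ether 10, and the three benzyl ethers to kaempferide (9). Using 9 supplies rings A, B and C with the 3-oxygen in place. The one demand is C8 over C6 selectivity in the iodination, which is secured by alkylating the 5-hydroxyl first.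

## Roads not taken

**Alternative 1:** Ring C would be cut at C4a–C4, C4–C3 and O1–C2. In the forward sense, iodophenol A2 (which already contains the bridge and the complete, benzylated ring D), carbon monoxide A4 and 4-ethynylanisole A3 would be joined by a palladium-catalysed carbonylative alkynylation, and the coupled intermediate would close through its phenol oxygen to flavone A1.
- Merits: the annulation is modular and is an established way to 2-arylchromones; ring B is attached last.
- Weak points: A1 is a flavone, so the 3-hydroxyl would have to be introduced afterwards by oxidation at C3 of a large, electron-rich, benzyl-ether-laden molecule. A2 presupposes a finished ring D and bridge, so the hardest part of the target still needs its own synthesis. The iodide of A2 lies between a benzyloxy group and a hydroxyl, which slows oxidative addition and insertion, and closure through the phenol can go 5-exo as well as 6-endo.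
- Comparison: as a single reaction the carbonylative annulation is better precedented than the Claisen closure of 15 and would be the safer step. The chosen plan sets against this that 9 brings rings A to C with the 3-oxygen already in place, that ring D and the bridge are made within the same sequence, and that the total is shorter.

**Alternative 2:** Ring A would be cut at CH2–C8 and C6–C7. Irradiation of diazo ketone A6 would extrude the diazo nitrogen, the ring D benzyl group would shift to the former diazo carbon (Wolff rearrangement), and the cumulated intermediate would close by 6π electrocyclization onto the neighbouring silyl enol ether to give phenol A5.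
- Merits: the bridge is fixed at C8 by construction, so no C6/C8 question arises, and the 5- and 7-oxygens come out differentiated.
- Weak points: A6 is a tetrasubstituted 4-pyranone carrying a diazo ketone next to a silyl enol ether. Its preparation would take many steps with mutually sensitive groups. The photolysis has to work in a molecule that contains a strongly absorbing pyranone and an aryl ketone, and the carbene can also add to the adjacent enol ether instead of rearranging. Ring D must again be made separately.
- Comparison: in regiochemical rigour at C8 this road is better than step 6 of the chosen plan, which relies on directing effects. The chosen plan sets against it a two-operation functionalization of a purchased flavonol, far fewer steps, and no need to rebuild ring A.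

**Alternative 3:** Ring D would be cut at D1–D2, D5–D6 and D2–D3. Heating cyclobutenone A8 with alkynyl ether A9 would give, by four-electron ring opening, (2+2) cycloaddition, second ring opening and 6π closure, phenol A7.
- Merits: ring D forms under neutral thermal conditions with regiochemistry fixed by the mechanism. The D6 oxygen arrives already methylated and D2 and D4 come out differentiated, so no selective methylation is needed. In this respect the alternative is better than the chosen plan, which depends on an acidity difference in step 12.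
- Weak points: D3 emerges as C–H. The 3-arylpropanoyl group would have to be introduced afterwards by Friedel–Crafts or Fries chemistry at the most hindered position of a molecule with acid-labile benzyl ethers and a Lewis-basic chromone. A9, a propargylic ynol ether on a flavone, requires acetylide chemistry with strong bases and is prone to isomerization and hydration. A8 needs its own preparation.
- Comparison: the benzannulation is better precedented for hexasubstituted phenols than the Claisen closure. The chosen plan sets against this that the acyl chain is part of the open precursor, so ring D appears with all six substituents in one step, and that all building blocks are simple.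

Key step: step 11

Remark on the chemistry: the poly-β-carbonyl compounds 8, 14, 15 and 16 are drawn as keto forms; they will be mixtures of enol tautomers and, where C2 and C4 are stereogenic, of stereoisomers, which is of no consequence because both carbons become sp2 in ring D. 3-[4-(Benzyloxy)phenyl]propanoic acid (1) is taken as a purchased compound.

## Route

Step 1
Reactants: 1 3-[4-(benzyloxy)phenyl]propanoic acid
Product: 3 methyl 5-[4-(benzyloxy)phenyl]-3-oxopentanoate, via acyl Meldrum's acid 2 (not isolated)
Conditions: Meldrum's acid, DCC, DMAP, CH2Cl2, 0 °C → rt; filter; then MeOH, reflux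
Reagents that add atoms: Meldrum's acid (2,2-dimethyl-1,3-dioxane-4,6-dione), CC1(C)OC(=O)CC(=O)O1; methanol, CO
Why: Oikawa–Yonemitsu β-keto ester synthesis: carbodiimide-mediated C-acylation of Meldrum's acid, then methanolysis of 2 with loss of acetone and CO2; the aryl benzyl ether is inert.

Step 2
Reactants: 3 methyl 5-[4-(benzyloxy)phenyl]-3-oxopentanoate
Product: 4 methyl 2-{2-[2-(4-benzyloxyphenyl)ethyl]-1,3-dioxolan-2-yl}acetate
Conditions: HOCH2CH2OH, p-TsOH·H2O (cat.), toluene, reflux (Dean–Stark)
Reagents that add atoms: ethylene glycol, OCCO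
Why: Acid-catalysed ketalization of the ketone of a β-keto ester with azeotropic removal of water, as for acetoacetates; it masks the future C7 carbonyl so that later only C4 lies between two ketones.

Step 3
Reactants: 4 methyl 2-{2-[2-(4-benzyloxyphenyl)ethyl]-1,3-dioxolan-2-yl}acetate
Product: 5 2-{2-[2-(4-benzyloxyphenyl)ethyl]-1,3-dioxolan-2-yl}-N-methoxy-N-methylacetamide
Conditions: MeNH(OMe)·HCl, i-PrMgCl, THF, −20 → 0 °C
Reagents that add atoms: N,O-dimethylhydroxylamine hydrochloride, CNOC.Cl
Why: Weinreb amide formation by aminolysis of the ester with the chloromagnesium amide of N,O-dimethylhydroxylamine; ketal and benzyl ether are stable to these conditions.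

Step 4
Reactants: 6 methyl 2-methylacetoacetate (methyl 2-methyl-3-oxobutanoate); 5 2-{2-[2-(4-benzyloxyphenyl)ethyl]-1,3-dioxolan-2-yl}-N-methoxy-N-methylacetamide
Product: 8 methyl 6-{2-[2-(4-benzyloxyphenyl)ethyl]-1,3-dioxolan-2-yl}-2-methyl-3,5-dioxohexanoate, via ester dianion 7 (not isolated)
Conditions: 6 (2 equiv), NaH, THF, 0 °C; n-BuLi, 0 °C; then 5, −78 → 0 °C; aq. NH4Cl
Reagents that add atoms: none
Why: Huckin–Weiler dianion chemistry: the terminal carbanion of 7 is acylated by the Weinreb amide (crossed Claisen acylation), and the chelated tetrahedral adduct prevents a second addition and releases the acidic 3,5-diketo ester only on quench.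

Step 5
Reactants: 9 kaempferide (3,5,7-trihydroxy-2-(4-methoxyphenyl)-4H-chromen-4-one)
Product: 10 3,5,7-tris(benzyloxy)-2-(4-methoxyphenyl)-4H-chromen-4-one
Conditions: BnBr (4.5 equiv), K2CO3, DMF, 70 °C
Reagents that add atoms: benzyl bromide, BrCc1ccccc1
Why: Williamson etherification; excess halide and heating are used because the 5-hydroxyl is hydrogen-bonded to the C4 carbonyl and reacts last.

Step 6
Reactants: 10 3,5,7-tris(benzyloxy)-2-(4-methoxyphenyl)-4H-chromen-4-one
Product: 11 3,5,7-tris(benzyloxy)-8-iodo-2-(4-methoxyphenyl)-4H-chromen-4-one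
Conditions: NIS (1.1 equiv), DMF, rt → 50 °C, dark
Reagents that add atoms: N-iodosuccinimide, O=C1CCC(=O)N1I
Why: Electrophilic aromatic iodination; 5-O-alkylated 5,7-dioxygenated flavones react at C8 (a free 5-hydroxyl would direct to C6), C6 is shielded by two benzyloxy groups, and the anisyl ring B is deactivated by the pyranone.

Step 7
Reactants: 11 3,5,7-tris(benzyloxy)-8-iodo-2-(4-methoxyphenyl)-4H-chromen-4-one
Product: 12 3,5,7-tris(benzyloxy)-8-(hydroxymethyl)-2-(4-methoxyphenyl)-4H-chromen-4-one
Conditions: Bu3SnCH2OH, Pd(PPh3)4 (cat.), 1,4-dioxane, 100 °C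
Reagents that add atoms: (tributylstannyl)methanol, OC[Sn](CCCC)(CCCC)CCCC
Why: Stille (Migita–Kosugi) hydroxymethylation of an aryl iodide under zerovalent palladium catalysis; the neutral conditions tolerate the benzyl ethers and the chromone.

Step 8
Reactants: 12 3,5,7-tris(benzyloxy)-8-(hydroxymethyl)-2-(4-methoxyphenyl)-4H-chromen-4-one
Product: 13 3,5,7-tris(benzyloxy)-8-(bromomethyl)-2-(4-methoxyphenyl)-4H-chromen-4-one
Conditions: CBr4, PPh3, CH2Cl2, 0 °C
Reagents that add atoms: carbon tetrabromide, BrC(Br)(Br)Br
Why: Appel bromination of an activated benzylic alcohol under neutral conditions, which spares the acid-sensitive 5-O-benzyl ether; the bromide is used at once.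

Step 9
Reactants: 8 methyl 6-{2-[2-(4-benzyloxyphenyl)ethyl]-1,3-dioxolan-2-yl}-2-methyl-3,5-dioxohexanoate; 13 3,5,7-tris(benzyloxy)-8-(bromomethyl)-2-(4-methoxyphenyl)-4H-chromen-4-one
Product: 14 methyl 6-{2-[2-(4-benzyloxyphenyl)ethyl]-1,3-dioxolan-2-yl}-2-methyl-3,5-dioxo-4-{[3,5,7-tris(benzyloxy)-2-(4-methoxyphenyl)-4-oxo-4H-chromen-8-yl]methyl}hexanoate
Conditions: K2CO3, acetone, rt → 40 °C (8 in 1.3-fold excess)
Reagents that add atoms: none
Why: C-alkylation of a β-diketone monoanion with a benzylic bromide; C4 between the C3 and C5 ketones is the most acidic site of 8, C2 is tertiary and less acidic, and C6 is only singly activated while C7 is a ketal; the carbonate base leaves the chromone untouched.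

Step 10
Reactants: 14 methyl 6-{2-[2-(4-benzyloxyphenyl)ethyl]-1,3-dioxolan-2-yl}-2-methyl-3,5-dioxo-4-{[3,5,7-tris(benzyloxy)-2-(4-methoxyphenyl)-4-oxo-4H-chromen-8-yl]methyl}hexanoate
Product: 15 methyl 9-[4-(benzyloxy)phenyl]-2-methyl-3,5,7-trioxo-4-{[3,5,7-tris(benzyloxy)-2-(4-methoxyphenyl)-4-oxo-4H-chromen-8-yl]methyl}nonanoate
Conditions: 1 M HCl, THF, rt
Reagents that add atoms: water, O
Why: Acid-catalysed hydrolysis of the dioxolane to the C7 ketone; dilute acid at room temperature should leave the aryl benzyl ethers intact, and the crude triketo ester is taken on directly because such chains cyclize on standing.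

Step 11
Reactants: 15 methyl 9-[4-(benzyloxy)phenyl]-2-methyl-3,5,7-trioxo-4-{[3,5,7-tris(benzyloxy)-2-(4-methoxyphenyl)-4-oxo-4H-chromen-8-yl]methyl}nonanoate
Product: 17 3,5,7-tris(benzyloxy)-8-({3-[3-(4-benzyloxyphenyl)propanoyl]-2,4,6-trihydroxy-5-methylphenyl}methyl)-2-(4-methoxyphenyl)-4H-chromen-4-one, via cyclohexanetrione 16 (not isolated)
Conditions: Mg(OMe)2 (5 equiv), MeOH, 25 → 65 °C; then 1 M HCl, 0 °C
Reagents that add atoms: none
Why: Proposed new method: Mg(OMe)2 deprotonates the most acidic site, the C6 methylene between the C5 and C7 ketones, and holds it as a magnesium diketonate; its central carbon adds to the C1 ester carbonyl, methoxide is expelled, and trione 16 enolizes to the aromatic, magnesium-bound acylphloroglucinol 17, which removes it from all equilibria. The closest known reaction type is the Mg(OMe)2- or alkali-methoxide-mediated Claisen (Dieckmann-type) cyclization of 3,5,7-triketo esters without substituents at C2 and C4 to acylphloroglucinols, the laboratory counterpart of the chalcone synthase closure; the 2-methyl and 4-arylmethyl groups are the untested element. Ring D closes in a 6-(enolendo)-exo-trig mode through bond C6–C1 (D3–D4). No stereocentre is created, and the C2 and C4 centres of 15 disappear on aromatization. The step needs Claisen closure from C6 to win over aldol addition of C2 to the C7 ketone, lactonization of the C5 enol onto C1, and retro-Claisen cleavage of the chain by methoxide. The substrate should secure this because C6 is its only unsubstituted doubly activated carbon, because the aldol mode would create a quaternary C2 that cannot aromatize and remains reversible, and because a 2-pyranone formed by lactonization is reopened by methoxide, so that only the Claisen path ends in an aromatic sink.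

Step 12
Reactants: 17 3,5,7-tris(benzyloxy)-8-({3-[3-(4-benzyloxyphenyl)propanoyl]-2,4,6-trihydroxy-5-methylphenyl}methyl)-2-(4-methoxyphenyl)-4H-chromen-4-one
Product: 18 3,5,7-tris(benzyloxy)-8-({3-[3-(4-benzyloxyphenyl)propanoyl]-2,4-dihydroxy-6-methoxy-5-methylphenyl}methyl)-2-(4-methoxyphenyl)-4H-chromen-4-one
Conditions: TMSCHN2 (1.1 equiv), toluene/MeOH 4:1, 0 °C → rt
Reagents that add atoms: (trimethylsilyl)diazomethane, C[Si](C)(C)C=[N+]=[N-]
Why: O-methylation of the most acidic phenol by a diazomethane equivalent; D6-OH is para to the ketone and the most acidic, whereas D2-OH and D4-OH flank the carbonyl and are held in hydrogen bonds, as in the selective 4-O-methylation of phloroacetophenones.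

Step 13
Reactants: 18 3,5,7-tris(benzyloxy)-8-({3-[3-(4-benzyloxyphenyl)propanoyl]-2,4-dihydroxy-6-methoxy-5-methylphenyl}methyl)-2-(4-methoxyphenyl)-4H-chromen-4-one
Product: 19 4'''-hydroxytrianguletin, 3,5,7-trihydroxy-8-({2,4-dihydroxy-3-[3-(4-hydroxyphenyl)propanoyl]-6-methoxy-5-methylphenyl}methyl)-2-(4-methoxyphenyl)-4H-chromen-4-one
Conditions: H2 (1 atm), 10% Pd/C, EtOAc/MeOH, rt
Reagents that add atoms: none
Why: Hydrogenolysis of four aryl benzyl ethers over Pd/C; the tetrasubstituted C2=C3 bond of the flavonol and the chelated aryl ketone should not be reduced at 1 atm and room temperature, and the neutral medium avoids scrambling of the methylene bridge.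

## Compound list

1 | 3-[4-(benzyloxy)phenyl]propanoic acid | OC(=O)CCc1ccc(OCc2ccccc2)cc1 | starting material
2 | 5-{3-[4-(benzyloxy)phenyl]-1-hydroxypropylidene}-2,2-dimethyl-1,3-dioxane-4,6-dione (acyl Meldrum's acid, formed in the flask) | CC1(C)OC(=O)C(=C(O)CCc2ccc(OCc3ccccc3)cc2)C(=O)O1 | intermediate
3 | methyl 5-[4-(benzyloxy)phenyl]-3-oxopentanoate | COC(=O)CC(=O)CCc1ccc(OCc2ccccc2)cc1 | intermediate
4 | methyl 2-{2-[2-(4-benzyloxyphenyl)ethyl]-1,3-dioxolan-2-yl}acetate | COC(=O)CC1(CCc2ccc(OCc3ccccc3)cc2)OCCO1 | intermediate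
5 | 2-{2-[2-(4-benzyloxyphenyl)ethyl]-1,3-dioxolan-2-yl}-N-methoxy-N-methylacetamide | CON(C)C(=O)CC1(CCc2ccc(OCc3ccccc3)cc2)OCCO1 | intermediate
6 | methyl 2-methylacetoacetate (methyl 2-methyl-3-oxobutanoate) | COC(=O)C(C)C(C)=O | starting material
7 | sodium lithium dianion (1,3-bis-enolate) of methyl 2-methyl-3-oxobutanoate (formed in the flask) | [Na+].[Li+].COC([O-])=C(C)C([O-])=C | intermediate
8 | methyl 6-{2-[2-(4-benzyloxyphenyl)ethyl]-1,3-dioxolan-2-yl}-2-methyl-3,5-dioxohexanoate (racemic, keto/enol mixture) | COC(=O)C(C)C(=O)CC(=O)CC1(CCc2ccc(OCc3ccccc3)cc2)OCCO1 | intermediate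
9 | kaempferide, 3,5,7-trihydroxy-2-(4-methoxyphenyl)-4H-chromen-4-one | COc1ccc(-c2oc3cc(O)cc(O)c3c(=O)c2O)cc1 | starting material
10 | 3,5,7-tris(benzyloxy)-2-(4-methoxyphenyl)-4H-chromen-4-one | COc1ccc(-c2oc3cc(OCc4ccccc4)cc(OCc4ccccc4)c3c(=O)c2OCc2ccccc2)cc1 | intermediate
11 | 3,5,7-tris(benzyloxy)-8-iodo-2-(4-methoxyphenyl)-4H-chromen-4-one | COc1ccc(-c2oc3c(I)c(OCc4ccccc4)cc(OCc4ccccc4)c3c(=O)c2OCc2ccccc2)cc1 | intermediate
12 | 3,5,7-tris(benzyloxy)-8-(hydroxymethyl)-2-(4-methoxyphenyl)-4H-chromen-4-one | COc1ccc(-c2oc3c(CO)c(OCc4ccccc4)cc(OCc4ccccc4)c3c(=O)c2OCc2ccccc2)cc1 | intermediate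
13 | 3,5,7-tris(benzyloxy)-8-(bromomethyl)-2-(4-methoxyphenyl)-4H-chromen-4-one | COc1ccc(-c2oc3c(CBr)c(OCc4ccccc4)cc(OCc4ccccc4)c3c(=O)c2OCc2ccccc2)cc1 | intermediate
14 | methyl 6-{2-[2-(4-benzyloxyphenyl)ethyl]-1,3-dioxolan-2-yl}-2-methyl-3,5-dioxo-4-{[3,5,7-tris(benzyloxy)-2-(4-methoxyphenyl)-4-oxo-4H-chromen-8-yl]methyl}hexanoate (mixture of stereoisomers and enol tautomers) | COC(=O)C(C)C(=O)C(Cc1c(OCc2ccccc2)cc(OCc2ccccc2)c2c1oc(-c1ccc(OC)cc1)c(OCc1ccccc1)c2=O)C(=O)CC1(CCc2ccc(OCc3ccccc3)cc2)OCCO1 | intermediate
15 | methyl 9-[4-(benzyloxy)phenyl]-2-methyl-3,5,7-trioxo-4-{[3,5,7-tris(benzyloxy)-2-(4-methoxyphenyl)-4-oxo-4H-chromen-8-yl]methyl}nonanoate (mixture of stereoisomers and enol tautomers) | COC(=O)C(C)C(=O)C(Cc1c(OCc2ccccc2)cc(OCc2ccccc2)c2c1oc(-c1ccc(OC)cc1)c(OCc1ccccc1)c2=O)C(=O)CC(=O)CCc1ccc(OCc2ccccc2)cc1 | intermediate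
16 | 2-{3-[4-(benzyloxy)phenyl]propanoyl}-4-methyl-6-{[3,5,7-tris(benzyloxy)-2-(4-methoxyphenyl)-4-oxo-4H-chromen-8-yl]methyl}cyclohexane-1,3,5-trione (non-aromatic tautomer, mixture of stereoisomers, formed in the flask) | CC1C(=O)C(Cc2c(OCc3ccccc3)cc(OCc3ccccc3)c3c2oc(-c2ccc(OC)cc2)c(OCc2ccccc2)c3=O)C(=O)C(C(=O)CCc2ccc(OCc3ccccc3)cc2)C1=O | intermediate
17 | 3,5,7-tris(benzyloxy)-8-({3-[3-(4-benzyloxyphenyl)propanoyl]-2,4,6-trihydroxy-5-methylphenyl}methyl)-2-(4-methoxyphenyl)-4H-chromen-4-one | COc1ccc(-c2oc3c(Cc4c(O)c(C(=O)CCc5ccc(OCc6ccccc6)cc5)c(O)c(C)c4O)c(OCc4ccccc4)cc(OCc4ccccc4)c3c(=O)c2OCc2ccccc2)cc1 | intermediate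
18 | 3,5,7-tris(benzyloxy)-8-({3-[3-(4-benzyloxyphenyl)propanoyl]-2,4-dihydroxy-6-methoxy-5-methylphenyl}methyl)-2-(4-methoxyphenyl)-4H-chromen-4-one | COc1ccc(-c2oc3c(Cc4c(O)c(C(=O)CCc5ccc(OCc6ccccc6)cc5)c(O)c(C)c4OC)c(OCc4ccccc4)cc(OCc4ccccc4)c3c(=O)c2OCc2ccccc2)cc1 | intermediate
19 | 4'''-hydroxytrianguletin, 3,5,7-trihydroxy-8-({2,4-dihydroxy-3-[3-(4-hydroxyphenyl)propanoyl]-6-methoxy-5-methylphenyl}methyl)-2-(4-methoxyphenyl)-4H-chromen-4-one | COc1ccc(-c2oc3c(Cc4c(O)c(C(=O)CCc5ccc(O)cc5)c(O)c(C)c4OC)c(O)cc(O)c3c(=O)c2O)cc1 | target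

## Step count and least certain steps

Total step count: 13.

Longest linear sequence: 9 steps (steps 1–4 and 9–13 from acid 1; the flavonol branch, steps 5–8 and 9–13 from kaempferide 9, is equally long).

**Step 11 (key step, Proposed new method).** The crowded chain may cyclize slowly, so that methoxide cleaves it at the 2-substituted 1,3-diketone (retro-Claisen at C3–C4 or C4–C5) before C6 reaches the ester. Aldol closure from C2 onto the C7 ketone followed by dehydration, or arrest at the 2-pyranone, would also divert material. The fallback uses known chemistry, gives up the ring closure and builds the bridge on a preformed ring D. It sets out from alcohol 12. Friedel–Crafts acylation of commercial 2-methylphloroglucinol with 3-(4-hydroxyphenyl)propanoic acid in BF3·OEt2 should give 1-(2,4,6-trihydroxy-3-methylphenyl)-3-(4-hydroxyphenyl)propan-1-one F1. Acid-catalysed Friedel–Crafts benzylation of F1 at its single free ring carbon with 12 (p-TsOH cat., MeCN) should give the tribenzyl bridged triol 3,5,7-tris(benzyloxy)-8-({2,4,6-trihydroxy-3-[3-(4-hydroxyphenyl)propanoyl]-5-methylphenyl}methyl)-2-(4-methoxyphenyl)-4H-chromen-4-one F2. Methylation of its most acidic hydroxyl with TMSCHN2 as in step 12 should give the D6 methyl ether 3,5,7-tris(benzyloxy)-8-({2,4-dihydroxy-3-[3-(4-hydroxyphenyl)propanoyl]-6-methoxy-5-methylphenyl}methyl)-2-(4-methoxyphenyl)-4H-chromen-4-one F3, and hydrogenolysis over Pd/C brings the sequence back to the route at target 19.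

**Step 9.** The diketonate of 8 may be alkylated on oxygen or twice at C4, and the electron-rich benzylic bromide 13 may ionize and be lost to solvolysis or self-condensation. The fallback replaces alkylation by condensation and reduction. It sets out from alcohol 12, which is oxidized with MnO2 to 3,5,7-tris(benzyloxy)-2-(4-methoxyphenyl)-4-oxo-4H-chromene-8-carbaldehyde F4. Proline-catalysed Knoevenagel condensation of F4 with 8 in the presence of a Hantzsch ester forms the alkylidene diketone methyl 6-{2-[2-(4-benzyloxyphenyl)ethyl]-1,3-dioxolan-2-yl}-2-methyl-3,5-dioxo-4-{[3,5,7-tris(benzyloxy)-2-(4-methoxyphenyl)-4-oxo-4H-chromen-8-yl]methylidene}hexanoate F5, which is reduced in the same flask by hydride transfer. Only mono-C-alkylation is possible, and the sequence returns to the route at 14.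

**Step 4.** Dianion 7 may act as a base towards the α-methylene of amide 5, after which the dioxolane can open by β-elimination, and acylation may stop short. The fallback replaces acylation by aldol addition and oxidation. It sets out from ester 4, which is reduced with i-Bu2AlH at −78 °C to 2-{2-[2-(4-benzyloxyphenyl)ethyl]-1,3-dioxolan-2-yl}acetaldehyde F6. Addition of dianion 7 at −78 °C should give methyl 6-{2-[2-(4-benzyloxyphenyl)ethyl]-1,3-dioxolan-2-yl}-5-hydroxy-2-methyl-3-oxohexanoate F7, and oxidation of the secondary alcohol with IBX returns to the route at 8.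

**Step 7.** Transfer of the hydroxymethyl group from tin to a doubly ortho-substituted arylpalladium intermediate may be slow, so that reduction of the C–I bond or homocoupling takes over. The fallback brings in the carbon as a vinyl group. It sets out from iodide 11. Suzuki–Miyaura coupling with CH2=CHBF3K (PdCl2(dppf), Cs2CO3) should give 3,5,7-tris(benzyloxy)-2-(4-methoxyphenyl)-8-vinyl-4H-chromen-4-one F8. Oxidative cleavage with OsO4 (cat.) and NaIO4 gives the 8-carbaldehyde F4 already described, and reduction with NaBH4 at 0 °C, where the aldehyde reacts far faster than the chromone carbonyl, returns to the route at 12.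

**Step 12.** Methylation may go on to a second hydroxyl, or selectivity may erode if the crowded D6 hydroxyl, flanked by the methyl group and the bridge, reacts more slowly than expected. The fallback differentiates the hydroxyls through their esters. It sets out from 17, which is peracetylated (Ac2O, pyridine, DMAP) to the ring D triacetate of 17, 3,5,7-tris(benzyloxy)-8-({2,4,6-triacetoxy-3-[3-(4-benzyloxyphenyl)propanoyl]-5-methylphenyl}methyl)-2-(4-methoxyphenyl)-4H-chromen-4-one F9. The acetate para to the ketone, the ester of the most acidic phenol, is removed selectively with imidazole in MeOH to give the D2,D4-diacetate with free D6 hydroxyl F10. Methylation with MeI and K2CO3 gives the D2,D4-diacetate D6 methyl ether F11, and K2CO3 in MeOH removes the two remaining acetates and returns to the route at 18.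

## Further compounds

F1 | step 11 | 1-(2,4,6-trihydroxy-3-methylphenyl)-3-(4-hydroxyphenyl)propan-1-one | Cc1c(O)cc(O)c(C(=O)CCc2ccc(O)cc2)c1O
F2 | step 11 | 3,5,7-tris(benzyloxy)-8-({2,4,6-trihydroxy-3-[3-(4-hydroxyphenyl)propanoyl]-5-methylphenyl}methyl)-2-(4-methoxyphenyl)-4H-chromen-4-one | COc1ccc(-c2oc3c(Cc4c(O)c(C(=O)CCc5ccc(O)cc5)c(O)c(C)c4O)c(OCc4ccccc4)cc(OCc4ccccc4)c3c(=O)c2OCc2ccccc2)cc1
F3 | step 11 | 3,5,7-tris(benzyloxy)-8-({2,4-dihydroxy-3-[3-(4-hydroxyphenyl)propanoyl]-6-methoxy-5-methylphenyl}methyl)-2-(4-methoxyphenyl)-4H-chromen-4-one | COc1ccc(-c2oc3c(Cc4c(O)c(C(=O)CCc5ccc(O)cc5)c(O)c(C)c4OC)c(OCc4ccccc4)cc(OCc4ccccc4)c3c(=O)c2OCc2ccccc2)cc1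
F4 | step 9 | 3,5,7-tris(benzyloxy)-2-(4-methoxyphenyl)-4-oxo-4H-chromene-8-carbaldehyde | COc1ccc(-c2oc3c(C=O)c(OCc4ccccc4)cc(OCc4ccccc4)c3c(=O)c2OCc2ccccc2)cc1
F5 | step 9 | methyl 6-{2-[2-(4-benzyloxyphenyl)ethyl]-1,3-dioxolan-2-yl}-2-methyl-3,5-dioxo-4-{[3,5,7-tris(benzyloxy)-2-(4-methoxyphenyl)-4-oxo-4H-chromen-8-yl]methylidene}hexanoate (E/Z mixture) | COC(=O)C(C)C(=O)C(=Cc1c(OCc2ccccc2)cc(OCc2ccccc2)c2c1oc(-c1ccc(OC)cc1)c(OCc1ccccc1)c2=O)C(=O)CC1(CCc2ccc(OCc3ccccc3)cc2)OCCO1
F6 | step 4 | 2-{2-[2-(4-benzyloxyphenyl)ethyl]-1,3-dioxolan-2-yl}acetaldehyde | O=CCC1(CCc2ccc(OCc3ccccc3)cc2)OCCO1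
F7 | step 4 | methyl 6-{2-[2-(4-benzyloxyphenyl)ethyl]-1,3-dioxolan-2-yl}-5-hydroxy-2-methyl-3-oxohexanoate (mixture of diastereomers) | COC(=O)C(C)C(=O)CC(O)CC1(CCc2ccc(OCc3ccccc3)cc2)OCCO1
F8 | step 7 | 3,5,7-tris(benzyloxy)-2-(4-methoxyphenyl)-8-vinyl-4H-chromen-4-one | COc1ccc(-c2oc3c(C=C)c(OCc4ccccc4)cc(OCc4ccccc4)c3c(=O)c2OCc2ccccc2)cc1
F9 | step 12 | 3,5,7-tris(benzyloxy)-8-({2,4,6-triacetoxy-3-[3-(4-benzyloxyphenyl)propanoyl]-5-methylphenyl}methyl)-2-(4-methoxyphenyl)-4H-chromen-4-one | COc1ccc(-c2oc3c(Cc4c(OC(C)=O)c(C(=O)CCc5ccc(OCc6ccccc6)cc5)c(OC(C)=O)c(C)c4OC(C)=O)c(OCc4ccccc4)cc(OCc4ccccc4)c3c(=O)c2OCc2ccccc2)cc1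
F10 | step 12 | 3,5,7-tris(benzyloxy)-8-({2,4-diacetoxy-3-[3-(4-benzyloxyphenyl)propanoyl]-6-hydroxy-5-methylphenyl}methyl)-2-(4-methoxyphenyl)-4H-chromen-4-one | COc1ccc(-c2oc3c(Cc4c(OC(C)=O)c(C(=O)CCc5ccc(OCc6ccccc6)cc5)c(OC(C)=O)c(C)c4O)c(OCc4ccccc4)cc(OCc4ccccc4)c3c(=O)c2OCc2ccccc2)cc1
F11 | step 12 | 3,5,7-tris(benzyloxy)-8-({2,4-diacetoxy-3-[3-(4-benzyloxyphenyl)propanoyl]-6-methoxy-5-methylphenyl}methyl)-2-(4-methoxyphenyl)-4H-chromen-4-one | COc1ccc(-c2oc3c(Cc4c(OC(C)=O)c(C(=O)CCc5ccc(OCc6ccccc6)cc5)c(OC(C)=O)c(C)c4OC)c(OCc4ccccc4)cc(OCc4ccccc4)c3c(=O)c2OCc2ccccc2)cc1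
A1 | alternative 1 | 5-(benzyloxy)-8-({2,4-bis(benzyloxy)-3-[3-(4-benzyloxyphenyl)propanoyl]-6-methoxy-5-methylphenyl}methyl)-7-hydroxy-2-(4-methoxyphenyl)-4H-chromen-4-one | COc1ccc(-c2cc(=O)c3c(OCc4ccccc4)cc(O)c(Cc4c(OCc5ccccc5)c(C(=O)CCc5ccc(OCc6ccccc6)cc5)c(OCc5ccccc5)c(C)c4OC)c3o2)cc1
A2 | alternative 1 | 1-{2,6-bis(benzyloxy)-3-[(4-benzyloxy-2,6-dihydroxy-3-iodophenyl)methyl]-4-methoxy-5-methylphenyl}-3-[4-(benzyloxy)phenyl]propan-1-one | COc1c(C)c(OCc2ccccc2)c(C(=O)CCc2ccc(OCc3ccccc3)cc2)c(OCc2ccccc2)c1Cc1c(O)cc(OCc2ccccc2)c(I)c1O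
A3 | alternative 1 | 4-ethynylanisole | COc1ccc(C#C)cc1
A4 | alternative 1 | carbon monoxide | [C-]#[O+]
A5 | alternative 2 | 3-(benzyloxy)-8-({2,4-bis(benzyloxy)-3-[3-(4-benzyloxyphenyl)propanoyl]-6-methoxy-5-methylphenyl}methyl)-5-(tert-butyldimethylsilyloxy)-7-hydroxy-2-(4-methoxyphenyl)-4H-chromen-4-one | COc1ccc(-c2oc3c(Cc4c(OCc5ccccc5)c(C(=O)CCc5ccc(OCc6ccccc6)cc5)c(OCc5ccccc5)c(C)c4OC)c(O)cc(O[Si](C)(C)C(C)(C)C)c3c(=O)c2OCc2ccccc2)cc1
A6 | alternative 2 | 1-diazo-1-{5-(benzyloxy)-3-[1-(tert-butyldimethylsilyloxy)ethenyl]-6-(4-methoxyphenyl)-4-oxo-4H-pyran-2-yl}-3-{2,4-bis(benzyloxy)-3-[3-(4-benzyloxyphenyl)propanoyl]-6-methoxy-5-methylphenyl}propan-2-one | COc1ccc(-c2oc(C(=[N+]=[N-])C(=O)Cc3c(OCc4ccccc4)c(C(=O)CCc4ccc(OCc5ccccc5)cc4)c(OCc4ccccc4)c(C)c3OC)c(C(=C)O[Si](C)(C)C(C)(C)C)c(=O)c2OCc2ccccc2)cc1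
A7 | alternative 3 | 3,5,7-tris(benzyloxy)-8-{[4-(benzyloxy)-2-hydroxy-6-methoxy-5-methylphenyl]methyl}-2-(4-methoxyphenyl)-4H-chromen-4-one | COc1ccc(-c2oc3c(Cc4c(O)cc(OCc5ccccc5)c(C)c4OC)c(OCc4ccccc4)cc(OCc4ccccc4)c3c(=O)c2OCc2ccccc2)cc1
A8 | alternative 3 | 3-(benzyloxy)-2-methylcyclobut-2-en-1-one | CC1=C(OCc2ccccc2)CC1=O
A9 | alternative 3 | 3,5,7-tris(benzyloxy)-8-(3-methoxyprop-2-yn-1-yl)-2-(4-methoxyphenyl)-4H-chromen-4-one | COC#CCc1c(OCc2ccccc2)cc(OCc2ccccc2)c2c1oc(-c1ccc(OC)cc1)c(OCc1ccccc1)c2=O
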